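**Retrosynthetic overview**

1. Feature: in the cyclohexane ring C5–C6–C7–C22–C21–C20, the fully substituted C7 (methyl C8, ether O9, ring bonds to C6 and C22) lies 1,4 to C20. O9 and C18 share one face and C5 carries oxygen. This is the pattern O1–C6(CH3) / C3–C2 / C4–OMe of 4-methoxy-6-methyl-2-pyranone.
2. Last ring, the tetrahydropyran C10–C11–C12–C14–O17–C18: O17–C14 and C12–Br are cut together (6-endo bromoetherification of a C12=C14 prenyl alkene by the C18 hydroxyl).
3. Second ring, the oxepane bridge of the 2-oxabicyclo[3.2.2]nonane: O9–C10 is cut (transannular reductive etherification of the C7 oxygen onto a C10 ketone).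
4. C18–C10 is cut to a C18 methyl ketone, made from the lactone carbonyl, and a 2-prenyl-1,3-dithiane anion (C10–C12, C14–C16). C22–O23 comes from an acyl group by Baeyer–Villiger oxidation, and C5–O4 from a masked ketone.
5. First ring, the carbocycle: C20–C21 and C7–C22 are cut by retro-[4+2] of a 2-oxabicyclo[2.2.2]octenone to the pyranone and N-acryloyl-2-oxazolidinone.

Key step: step 3

Remark: locants C1–O23 follow the heavy-atom order of the target SMILES. β is the face of the cyclohexane ring that carries O9 and C18, and α is the opposite face. In these locants the target is (5S,7R,10S,12S,18S,20R,22R).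

**Step 1**
Reactants: 1 4-hydroxy-6-methyl-2H-pyran-2-one (triacetic acid lactone)
Product: 2 4-methoxy-6-methyl-2H-pyran-2-one
Conditions: Me2SO4, K2CO3, acetone, reflux
Reagents that add atoms: dimethyl sulfate, COS(=O)(=O)OC
Why: Williamson-type O-methylation, in which the vinylogous carboxylic acid OH at C4 is the only acidic site and its potassium salt is alkylated on oxygen by the hard electrophile; no stereocentre is formed.

**Step 2**
Reactants: 3 1,3-oxazolidin-2-one; 4 acryloyl chloride
Product: 5 3-acryloyl-1,3-oxazolidin-2-one
Conditions: Et3N, LiCl, THF, 0 °C to rt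
Reagents that add atoms: none
Why: N-acylation of the carbamate nitrogen, made nucleophilic by lithium coordination and Et3N, at a temperature low enough to keep the acrylate from polymerising; no stereocentre is formed.

**Step 3**
Reactants: 2 4-methoxy-6-methyl-2H-pyran-2-one; 5 3-acryloyl-1,3-oxazolidin-2-one
Product: 6 3-[(1R,4R,7R)-5-methoxy-1-methyl-3-oxo-2-oxabicyclo[2.2.2]oct-5-ene-7-carbonyl]-1,3-oxazolidin-2-one (endo adduct)
Conditions: [Cu((R,R)-t-Bu-box)](SbF6)2 (10 mol %; t-Bu-box = 2,2'-(propane-2,2-diyl)bis(4-tert-butyl-4,5-dihydrooxazole)), CH2Cl2, 0 °C to rt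
Reagents that add atoms: none
Why: Proposed new method: the imide binds the divalent copper centre through both carbonyl oxygens in a square-planar complex, which locks the s-cis acryloyl conformer and lowers its LUMO, so that the push–pull diene C3=C4(OMe)–C5=C6(CH3) of 2 can add in a normal-demand, concerted but asynchronous [4+2] in which C3–Cβ (C20–C21) bonding runs ahead of C6–Cα (C7–C22). The closest known reactions are the cycloadditions of 5 to cyclopentadiene, cyclohexa-1,3-diene and furan under the same cationic copper bis(oxazoline) complexes, and the thermal, high-pressure or Lewis-acid Diels–Alder reactions of 2-pyranones with acrylates that stop at 2-oxabicyclo[2.2.2]octenones; their combination on a 4-alkoxy-2-pyranone is what is new. One ring is closed, the cyclohexene C5–C6–C7–C22–C21–C20, by suprafacial–suprafacial addition across C3 and C6 of the heteroarene, which turns the O1–C2 ester unit into the O9–C18 lactone bridge. C7 and C20 are tied to each other by that suprafacial addition (O9 and C18 end up cis-1,4), C22 is set relative to them by the endo rule (imide carbonyl under the diene, hence syn to the enol-ether bridge and anti to the lactone bridge), and the absolute sense comes from the tert-butyl group of the (R,R) ligand, which covers the α-Re face of the bound acrylimide and leaves the α-Si face open, the mirror image of the known (S,S)/α-Re pairing. The step needs regio-, endo- and enantiofacial selectivity and retention of CO2: the 4-methoxy group and the ring oxygen both make C3 the nucleophilic terminus, so it bonds to the electrophilic β-carbon, two-point binding of the imide secures the other two selectivities, and a temperature at or below ambient keeps the bridged lactone from cycloreversion.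

**Step 4**
Reactants: 6 endo imide adduct
Product: 7 S-ethyl (1R,4R,7R)-5-methoxy-1-methyl-3-oxo-2-oxabicyclo[2.2.2]oct-5-ene-7-carbothioate
Conditions: EtSH, n-BuLi, THF, 0 °C; aq NH4Cl
Reagents that add atoms: ethanethiol, CCS
Why: Acyl transfer (thiolysis) at the activated exocyclic imide carbonyl by the soft, weakly basic thiolate, which leaves C22 and the enol ether untouched, while any addition to the strained lactone is reversed by re-closure of the tertiary alkoxide.

**Step 5**
Reactants: 7 enol-ether thioester
Product: 8 S-ethyl (1R,4R,7R)-5,5-dimethoxy-1-methyl-3-oxo-2-oxabicyclo[2.2.2]octane-7-carbothioate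
Conditions: MeOH, camphorsulfonic acid (cat.), 0 °C
Reagents that add atoms: methanol, CO
Why: Acid-catalysed addition of methanol to the enol ether (ketalisation through the C5 oxocarbenium ion after protonation at C6) masks the future C5 ketone in a form that tolerates peracid and organometallic reagents and removes the only peracid-sensitive alkene; no stereocentre is touched.

**Step 6**
Reactants: 8 ketal thioester
Product: 9 (1R,4R,7R)-7-acetyl-5,5-dimethoxy-1-methyl-2-oxabicyclo[2.2.2]octan-3-one
Conditions: Me2CuLi (MeLi, CuI), Et2O, −78 °C; aq NH4Cl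
Reagents that add atoms: lithium dimethylcuprate (from MeLi and CuI), [Li+].C[Cu-]C
Why: Ketone synthesis from a thioester and a Gilman cuprate, in which the soft reagent displaces thiolate and stops at the ketone, does not attack the lactone or the ketal, and is too weakly basic to epimerise C22.

**Step 7**
Reactants: 9 endo methyl ketone
Product: 10 (1R,4R,7R)-5,5-dimethoxy-1-methyl-3-oxo-2-oxabicyclo[2.2.2]octan-7-yl acetate
Conditions: mCPBA, NaHCO3, CH2Cl2, rt
Reagents that add atoms: 3-chloroperoxybenzoic acid, OOC(=O)c1cccc(Cl)c1
Why: Baeyer–Villiger oxidation, in which the secondary carbon C22 of the Criegee adduct migrates in preference to methyl and with retention, so that the endo (α) C–C bond becomes the α C22–O23 bond while the buffer protects the ketal.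

**Step 8**
Reactants: 10 acetoxy lactone
Product: 11 (1R,4R,5R)-4,5-dihydroxy-N,2,2-trimethoxy-N,4-dimethylcyclohexane-1-carboxamide
Conditions: MeNH(OMe)·HCl, i-PrMgCl, THF, −20 to 0 °C; aq NH4Cl
Reagents that add atoms: N,O-dimethylhydroxylamine hydrochloride, CNOC.Cl
Why: Aminolysis of both esters by the magnesium amide (Weinreb amide synthesis), in which release of boat strain drives opening of the bridged lactone to the C18 amide and the free C7 tertiary alcohol with the C7–O9 bond intact, the acetate is cleaved in the same operation, and the non-acidic medium spares the ketal and C20.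

**Step 9**
Reactants: 11 diol Weinreb amide
Product: 12 (1R,4R,5R)-5-(tert-butyldimethylsilyloxy)-4-hydroxy-N,2,2-trimethoxy-N,4-dimethylcyclohexane-1-carboxamide
Conditions: TBSCl, imidazole, DMF, rt
Reagents that add atoms: tert-butyldimethylsilyl chloride, CC(C)(C)[Si](C)(C)Cl
Why: Imidazole-catalysed silylation distinguishes the secondary C22 hydroxyl from the tertiary C7 hydroxyl on steric grounds.

**Step 10**
Reactants: 12 C22 silyl ether
Product: 13 (1R,4R,5R)-5-(tert-butyldimethylsilyloxy)-N,2,2-trimethoxy-N,4-dimethyl-4-(triethylsilyloxy)cyclohexane-1-carboxamide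
Conditions: TESOTf, 2,6-lutidine, CH2Cl2, −78 °C
Reagents that add atoms: triethylsilyl triflate, CC[Si](CC)(CC)OS(=O)(=O)C(F)(F)F
Why: The more reactive silyl triflate silylates the hindered tertiary alcohol at low temperature, which blocks lactol formation during the carbonyl additions and provides the silyl ether that later serves as the oxygen nucleophile.

**Step 11**
Reactants: 13 bis-silylated Weinreb amide
Product: 14 1-[(1S,4R,5R)-5-(tert-butyldimethylsilyloxy)-2,2-dimethoxy-4-methyl-4-(triethylsilyloxy)cyclohexyl]ethan-1-one (C18 methyl ketone)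
Conditions: MeMgBr, THF, 0 °C; aq NH4Cl
Reagents that add atoms: methylmagnesium bromide, C[Mg]Br
Why: Weinreb ketone synthesis, in which the chelated tetrahedral adduct survives until the quench, so that a single methyl group (C19) is delivered and C20 is never exposed to base as a ketone.

**Step 12**
Reactants: 15 1,3-dithiane; 16 1-bromo-3-methylbut-2-ene (prenyl bromide)
Product: 18 2-(3-methylbut-2-en-1-yl)-1,3-dithiane, via 2-lithio-1,3-dithiane 17 (not isolated)
Conditions: n-BuLi, THF, −30 °C; then 16, −78 °C to rt
Reagents that add atoms: none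
Why: Corey–Seebach umpolung, in which deprotonation between the sulfur atoms and SN2 alkylation at the primary carbon of the allylic bromide give the masked 4-methylpent-3-enoyl anion that holds C10–C12 and C14–C16.

**Step 13**
Reactants: 14 C18 methyl ketone; 18 2-prenyl-1,3-dithiane
Product: 20 (18S)-carbinol (C20 β-[1-hydroxy-1-(2-prenyl-1,3-dithian-2-yl)ethyl]; C5 dimethyl ketal; C7 β-OSiEt3/α-CH3; C22 α-OTBS), via 2-lithio-2-prenyl-1,3-dithiane 19 (not isolated)
Conditions: 18, n-BuLi, THF, −20 °C; then 14 precomplexed to LaCl3·2LiCl, THF, −78 to −40 °C; aq NH4Cl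
Reagents that add atoms: none
Why: Corey–Seebach addition of the acyl anion equivalent to the Lewis-acid-activated methyl ketone under Felkin–Anh control, in which, in the chair that holds the acetyl group equatorial, the fully substituted ketal carbon C5 is the large group on C20 and lies anti to the incoming carbanion, which passes over H20 on the C21 side and sets (18S).

**Step 14**
Reactants: 20 ketal carbinol
Product: 21 C5 ketone (other groups and centres as in 20)
Conditions: PPTS (cat.), acetone/H2O 10:1, rt
Reagents that add atoms: water, O
Why: Mild acid hydrolysis of the strained dimethyl ketal, which is far more labile than the dithiane or the silyl ethers, frees the C5 ketone only after C18 has ceased to be a carbonyl group, so that C20 never lies between two carbonyl groups.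

**Step 15**
Reactants: 21 β-hydroxy ketone
Product: 23 (5S)-alcohol (C5 β-OH syn to the C18 OH; other groups as in 21), via diethylborinate 22 (not isolated)
Conditions: Et2BOMe, THF/MeOH 4:1, −78 °C; NaBH4; AcOH quench, MeOH co-evaporation
Reagents that add atoms: none
Why: Narasaka–Prasad reduction, in which boron links O17 to the C5 carbonyl oxygen on the β face, which also carries the axial C7 silyloxy group, so that external hydride enters from the α face and gives the axial (5S) alcohol, syn to O17 and cis to C18 and O9, under conditions not basic enough for retro-aldol cleavage.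

**Step 16**
Reactants: 23 1,3-diol
Product: 24 C5 acetate (C18 OH free)
Conditions: Ac2O, DMAP, pyridine, CH2Cl2, rt
Reagents that add atoms: acetic anhydride, CC(=O)OC(C)=O
Why: DMAP-catalysed acetylation takes place at the only secondary hydroxyl, the tertiary C18 hydroxyl being too hindered to react.

**Step 17**
Reactants: 24 acetate carbinol
Product: 25 C18 trimethylsilyl ether of 24
Conditions: TMSOTf, 2,6-lutidine, CH2Cl2, −78 to 0 °C
Reagents that add atoms: trimethylsilyl triflate, C[Si](C)(C)OS(=O)(=O)C(F)(F)F
Why: Silyl triflate silylation caps the tertiary hydroxyl, so that the later Lewis-acid step runs without free protons, without α-ketol rearrangement and with a bulky group on O17.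

**Step 18**
Reactants: 25 fully protected dithiane
Product: 26 C10 ketone (C18(OTMS)(CH3)–C(=O)–CH2–CH=C(CH3)2 side chain; C5 β-OAc; C7 β-OSiEt3; C22 α-OTBS)
Conditions: MeI, CaCO3, MeCN/H2O 4:1, 45 °C
Reagents that add atoms: water, O
Why: Alkylative hydrolysis of the dithiane (S-methylation, ring opening, addition of water) under CaCO3 buffer unmasks the ketone without electrophilic halogen or mercury salts, which would attack the trisubstituted alkene, and without base, which would move the alkene into conjugation.

**Step 19**
Reactants: 26 silyloxy ketone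
Product: 28 (10S)-2-oxabicyclo[3.2.2]nonane alcohol (bridge C7–O9–C10–C18–C20; C10 prenyl; C18 OH and CH3; C5 OAc; C22 OTBS), via cage trimethylsilyl ether 27 (not isolated)
Conditions: Et3SiH, TMSOTf (0.3 equiv), CH2Cl2, −78 to −20 °C; then 1 M HCl, THF, 0 °C
Reagents that add atoms: none
Why: Silyl-triflate-catalysed reductive etherification, in which the C7 silyl ether adds across the boat cyclohexane to the activated C10 ketone, loss of siloxane gives the bridged oxocarbenium ion O9=C10, and Et3SiH delivers hydride to the face turned toward the C21–C22 bridge, anti to the C18–O17 bond (polar Felkin–Anh) and away from the C5 acetoxy and O17 silyl groups that fill the other face, which sets (10S) with H10 cis to C19 before the acid wash removes the labile trimethylsilyl group.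

**Step 20**
Reactants: 28 cage alcohol
Product: 29 C22 tert-butyldimethylsilyl ether of the target ((12S)-bromotetrahydropyran)
Conditions: NBS, (CF3)2CHOH, 4 Å MS, 0 °C, dark
Reagents that add atoms: N-bromosuccinimide, O=C1CCC(=O)N1Br
Why: Bromoetherification, in which the bromonium ion of the electron-rich C12=C14 alkene is opened by O17 at the tertiary carbon C14 (Markovnikov, 6-endo) through a chair that keeps C20 equatorial on the new ring, and the anti addition places bromine equatorial and cis to C19, that is (12S), the 5-exo tetrahydrofuran isomer being the expected by-product.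

**Step 21**
Reactants: 29 silyl ether
Product: 30 target CNP0247588.2
Conditions: HF·pyridine, THF, 0 °C to rt
Reagents that add atoms: none
Why: Fluoride-driven cleavage of the Si–O bond under mildly acidic conditions frees O23 without migration or hydrolysis of the acetate and without elimination or substitution of the secondary bromide.

**Compound list**

1 | 4-hydroxy-6-methyl-2H-pyran-2-one | CC1=CC(O)=CC(=O)O1 | starting material
2 | 4-methoxy-6-methyl-2H-pyran-2-one | COC1=CC(=O)OC(C)=C1 | intermediate
3 | 1,3-oxazolidin-2-one | O=C1NCCO1 | starting material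
4 | acryloyl chloride | C=CC(Cl)=O | starting material
5 | 3-acryloyl-1,3-oxazolidin-2-one | C=CC(=O)N1CCOC1=O | intermediate
6 | endo imide adduct, (1R,4R,7R) | COC1=C[C@@]2(C)OC(=O)[C@@H]1C[C@H]2C(=O)N1CCOC1=O | intermediate
7 | enol-ether S-ethyl thioester | COC1=C[C@@]2(C)OC(=O)[C@@H]1C[C@H]2C(=O)SCC | intermediate
8 | dimethyl ketal S-ethyl thioester | COC1(OC)C[C@@]2(C)OC(=O)[C@@H]1C[C@H]2C(=O)SCC | intermediate
9 | endo methyl ketone | COC1(OC)C[C@@]2(C)OC(=O)[C@@H]1C[C@H]2C(C)=O | intermediate
10 | endo acetate | COC1(OC)C[C@@]2(C)OC(=O)[C@@H]1C[C@H]2OC(C)=O | intermediate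
11 | diol Weinreb amide | COC1(OC)C[C@@](C)(O)[C@H](O)C[C@H]1C(=O)N(C)OC | intermediate
12 | C22 TBS ether | COC1(OC)C[C@@](C)(O)[C@H](O[Si](C)(C)C(C)(C)C)C[C@H]1C(=O)N(C)OC | intermediate
13 | C22 TBS, C7 TES ether | COC1(OC)C[C@@](C)(O[Si](CC)(CC)CC)[C@H](O[Si](C)(C)C(C)(C)C)C[C@H]1C(=O)N(C)OC | intermediate
14 | C18 methyl ketone | COC1(OC)C[C@@](C)(O[Si](CC)(CC)CC)[C@H](O[Si](C)(C)C(C)(C)C)C[C@H]1C(C)=O | intermediate
15 | 1,3-dithiane | C1CSCSC1 | starting material
16 | 1-bromo-3-methylbut-2-ene | CC(C)=CCBr | starting material
17 | 2-lithio-1,3-dithiane | [Li]C1SCCCS1 | intermediate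
18 | 2-(3-methylbut-2-en-1-yl)-1,3-dithiane | CC(C)=CCC1SCCCS1 | intermediate
19 | 2-lithio-2-prenyl-1,3-dithiane | [Li]C1(CC=C(C)C)SCCCS1 | intermediate
20 | (18S)-carbinol, C5 ketal | COC1(OC)C[C@@](C)(O[Si](CC)(CC)CC)[C@H](O[Si](C)(C)C(C)(C)C)C[C@H]1[C@](C)(O)C1(CC=C(C)C)SCCCS1 | intermediate
21 | C5 ketone | O=C1C[C@@](C)(O[Si](CC)(CC)CC)[C@H](O[Si](C)(C)C(C)(C)C)C[C@H]1[C@](C)(O)C1(CC=C(C)C)SCCCS1 | intermediate
22 | O17 diethylborinate of 21 | O=C1C[C@@](C)(O[Si](CC)(CC)CC)[C@H](O[Si](C)(C)C(C)(C)C)C[C@H]1[C@](C)(OB(CC)CC)C1(CC=C(C)C)SCCCS1 | intermediate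
23 | (5S)-alcohol, syn 1,3-diol | O[C@H]1C[C@@](C)(O[Si](CC)(CC)CC)[C@H](O[Si](C)(C)C(C)(C)C)C[C@H]1[C@](C)(O)C1(CC=C(C)C)SCCCS1 | intermediate
24 | C5 acetate | CC(=O)O[C@H]1C[C@@](C)(O[Si](CC)(CC)CC)[C@H](O[Si](C)(C)C(C)(C)C)C[C@H]1[C@](C)(O)C1(CC=C(C)C)SCCCS1 | intermediate
25 | C5 acetate, O17 TMS ether | CC(=O)O[C@H]1C[C@@](C)(O[Si](CC)(CC)CC)[C@H](O[Si](C)(C)C(C)(C)C)C[C@H]1[C@](C)(O[Si](C)(C)C)C1(CC=C(C)C)SCCCS1 | intermediate
26 | C10 ketone | CC(=O)O[C@H]1C[C@@](C)(O[Si](CC)(CC)CC)[C@H](O[Si](C)(C)C(C)(C)C)C[C@H]1[C@](C)(O[Si](C)(C)C)C(=O)CC=C(C)C | intermediate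
27 | cage trimethylsilyl ether | CC(=O)O[C@H]1C[C@@]2(C)O[C@@H](CC=C(C)C)[C@@](C)(O[Si](C)(C)C)[C@@H]1C[C@H]2O[Si](C)(C)C(C)(C)C | intermediate
28 | cage alcohol | CC(=O)O[C@H]1C[C@@]2(C)O[C@@H](CC=C(C)C)[C@@](C)(O)[C@@H]1C[C@H]2O[Si](C)(C)C(C)(C)C | intermediate
29 | target C22 TBS ether | CC(=O)O[C@H]1C[C@@]2(C)O[C@H]3C[C@H](Br)C(C)(C)O[C@@]3(C)[C@@H]1C[C@H]2O[Si](C)(C)C(C)(C)C | intermediate
30 | CNP0247588.2 | CC(=O)O[C@H]1C[C@@]2(C)O[C@H]3C[C@H](Br)C(C)(C)O[C@@]3(C)[C@@H]1C[C@H]2O | target

Total step count: 21. Longest linear sequence: 19 (steps 1, 3–11 and 13–21).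

**Steps most likely to fail**

**Step 3.**
- What may go wrong: the pyranone may be too poor a diene at temperatures where CO2 is retained.
- Its carbonyl oxygen, or that of the product, may sequester the copper.
- A stepwise pathway may end in conjugate alkylation at C3 with re-aromatisation instead of ring closure.
- Endo or enantiofacial control may leak.
- Fallback (known chemistry), setting out from 2: (4S)-4-benzyl-1,3-oxazolidin-2-one is acylated with 4 as in step 2 to (4S)-3-acryloyl-4-benzyl-1,3-oxazolidin-2-one F1.
- 2 and F1 are then compressed to about 12 kbar in CH2Cl2 at room temperature. The uncatalysed high-pressure cycloaddition of 2-pyranones to acrylic dienophiles with retention of the CO2 bridge is established, and it favours the concerted path.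
- The covalent auxiliary turns the enantiomer problem into a separation of diastereomers, from which the endo benzyloxazolidinone adduct F2 is taken by chromatography or crystallisation.
- LiSEt as in step 4 removes the auxiliary, and the route is rejoined at 7.

**Step 19.**
- What may go wrong: closure of the hindered tertiary silyl ether onto the neopentyl ketone may be outrun by direct silane reduction of the carbonyl group.
- The oxocarbenium ion may lose a proton at C11, so that the alkene drifts into conjugation.
- Hydride may enter from the wrong face.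
- Fallback, setting out from 25: the C10 electrophile is generated from the dithiane itself. S-Methylation (MeOTf, 4 Å MS, CH2Cl2, −40 °C to rt) opens the dithiane to a thionium ion, a stronger electrophile than the silylated ketone.
- The C7 silyl ether traps this ion with loss of its silyl group, giving the bridged O,S-ketal F3.
- Homolytic C–S cleavage (Ph3SnH, AIBN, toluene, 80 °C) gives the C10 α-oxy radical, which abstracts hydrogen on the open face toward the C21–C22 bridge.
- The route is rejoined at 27, which the acid wash of step 19 converts to 28.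

**Step 13.**
- What may go wrong: the hindered tertiary carbanion may enolise the methyl ketone instead of adding to it.
- The crowded transition state may erode the facial selectivity.
- Fallback, setting out from 14: the C10–C18 bond is made first with the smaller nucleophile, and the C10–C11 bond afterwards.
- 2-Lithio-1,3-dithiane 17, generated as in step 12, is added to 14 under the same Felkin–Anh bias to give the C10-unsubstituted dithianyl carbinol F4.
- Two equivalents of n-BuLi (THF, −30 to 0 °C) give the O,C-dilithio derivative F5, in which the alkoxide cannot leave by β-elimination.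
- C-Alkylation of F5 with 16 rejoins the route at 20.

**Further compounds**

F1 | step 3 | (4S)-3-acryloyl-4-benzyl-1,3-oxazolidin-2-one | C=CC(=O)N1[C@@H](Cc2ccccc2)COC1=O
F2 | step 3 | endo benzyloxazolidinone adduct | COC1=C[C@@]2(C)OC(=O)[C@@H]1C[C@H]2C(=O)N1[C@@H](Cc2ccccc2)COC1=O
F3 | step 19 | bridged O,S-ketal (C10 configuration not defined, erased in the radical step) | CC(=O)O[C@H]1C[C@@]2(C)OC(CC=C(C)C)(SCCCSC)[C@@](C)(O[Si](C)(C)C)[C@@H]1C[C@H]2O[Si](C)(C)C(C)(C)C
F4 | step 13 | C10-unsubstituted dithianyl carbinol | COC1(OC)C[C@@](C)(O[Si](CC)(CC)CC)[C@H](O[Si](C)(C)C(C)(C)C)C[C@H]1[C@](C)(O)C1SCCCS1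
F5 | step 13 | O,C-dilithio derivative of F4 | COC1(OC)C[C@@](C)(O[Si](CC)(CC)CC)[C@H](O[Si](C)(C)C(C)(C)C)C[C@H]1[C@](C)(O[Li])C1([Li])SCCCS1
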